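**Retrosynthetic overview**
1. Target 31 ⇒ C6 acylation of 29 with 30 ⇒ C6–OH-directed epoxidation of the isopropenyl group of 28 ⇒ C5 esterification of 25 with 26.
2. The C4=CH2/C5–OH unit of 25 ⇒ hydroxyl-directed 4,5-epoxide 23 opened by titanocene chloride; the 1′-acetoxy/2-oxo unit ⇒ isoxazoline 18.
3. 18 ⇒ oxime 16: an intramolecular nitrile oxide–alkene [3+2] cycloaddition onto a (Z)-propenyl group closes the cyclopentane (C1–C2 bond) and sets C1 and C1′.
4. 16 ⇒ 12: a Claisen [3,3] rearrangement of a cyclohexenyl vinyl ether makes the C3a–C3 bond with 1,3-chirality transfer.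
5. 12 ⇒ (R)-carvone 1 (trans α′-allylation, Wharton 1,3-transposition, α′-oxygenation). Ring order: six-membered ring bought; cyclopentane and a temporary isoxazoline ring formed together; isoxazoline opened; oxirane last.

Assumption: bicyclic compounds are numbered as octahydro-1H-inden-2-ones (C1 side-chain carbon, C2 ketone, C3a/C7a ring fusion, C4 methylidene carbon, C5/C6 oxygenated, C7 isopropenyl-bearing, C1′ side-chain carbinol); 2, 13, 26 and 30 are bought.

**Step 1**
Reactants: 1 (R)-carvone; 2 allyl bromide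
Product: 3 (5R,6S)-6-allylcarvone
Conditions: LiN(iPr)2, THF, −78 °C; then 2, DMPU, −78 → −20 °C
Reagents that add atoms: none
Why: Kinetic α′-enolate alkylation, in which the electrophile enters anti to the neighbouring isopropenyl group, so C5 of carvone sets the trans C6 centre (future C7a).

**Step 2**
Reactants: 3 (5R,6S)-6-allylcarvone
Product: 4 epoxy ketone
Conditions: H2O2 (30 %), NaOH (aq, cat.), MeOH, 0 °C
Reagents that add atoms: hydrogen peroxide, OO
Why: Weitz–Scheffer nucleophilic epoxidation touches only the enone alkene and adds anti to the isopropenyl group (these oxirane centres are erased in step 4).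

**Step 3**
Reactants: 4 epoxy ketone
Product: 6 4-allyl-2-methyl-5-isopropenylcyclohex-2-en-1-ol, via epoxy hydrazone 5 (not isolated)
Conditions: N2H4·H2O, AcOH (cat.), MeOH, 0 °C → rt
Reagents that add atoms: none
Why: Wharton rearrangement (hydrazone, vinyl diazene, loss of N2) transposes the oxygen 1,3 and moves the alkene next to the allyl-bearing carbon without touching the two existing stereocentres.

**Step 4**
Reactants: 6 4-allyl-2-methyl-5-isopropenylcyclohex-2-en-1-ol
Product: 7 (4R,5R)-4-allyl-2-methyl-5-isopropenylcyclohex-2-en-1-one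
Conditions: Dess–Martin periodinane, NaHCO3, CH2Cl2, rt
Reagents that add atoms: none
Why: Dess–Martin oxidation of the allylic alcohol gives the transposed enone, which is needed for α′-oxygenation and for setting the carbinol configuration in step 7.

**Step 5**
Reactants: 7 (4R,5R)-4-allyl-2-methyl-5-isopropenylcyclohex-2-en-1-one
Product: 8 TBS dienol ether
Conditions: LiN(iPr)2, THF, −78 °C; then TBSOTf, −78 → 0 °C
Reagents that add atoms: tert-butyldimethylsilyl trifluoromethanesulfonate, CC(C)(C)[Si](C)(C)OS(=O)(=O)C(F)(F)F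
Why: Kinetic deprotonation of a cyclohexenone occurs at the α′-CH2, and O-silylation traps the cross-conjugated dienolate.

**Step 6**
Reactants: 8 TBS dienol ether
Product: 10 6-silyloxy enone, via silyloxy oxirane 9 (not isolated)
Conditions: mCPBA (1.0 equiv), NaHCO3, CH2Cl2, −20 → 0 °C
Reagents that add atoms: 3-chloroperoxybenzoic acid, O=C(OO)c1cccc(Cl)c1
Why: Rubottom oxidation, in which the electron-rich enol ether is epoxidised anti to the adjacent isopropenyl group and 1,4-silyl migration gives the α-silyloxy ketone with the new C6–O trans to isopropenyl (also the thermodynamic epimer).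

**Step 7**
Reactants: 10 6-silyloxy enone
Product: 11 allyl cyclohexenol
Conditions: NaBH4, CeCl3·7H2O, MeOH, −78 °C
Reagents that add atoms: none
Why: Luche 1,2-reduction with axial hydride delivery gives the equatorial C1 alcohol, trans to the neighbouring silyl ether and cis to isopropenyl; this oxygen only relays chirality in step 9.

**Step 8**
Reactants: 11 allyl cyclohexenol
Product: 12 (Z)-propenyl cyclohexenol
Conditions: CoBr2[Ph2PCH2C(CH3)2CH2PPh2] (5 mol %), Zn, ZnI2, Ph2PH (10 mol % each), CH2Cl2, rt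
Reagents that add atoms: none
Why: Cobalt-hydride-catalysed one-position alkene migration under kinetic control converts only the monosubstituted terminal alkene into the (Z)-2-alkene, while the 1,1-disubstituted and trisubstituted alkenes do not insert.

**Step 9**
Reactants: 12 (Z)-propenyl cyclohexenol; 13 ethyl vinyl ether
Product: 15 (Z)-propenyl aldehyde, via allyl vinyl ether 14 (not isolated)
Conditions: 13 (solvent), Hg(OAc)2 (0.2 equiv), reflux; evaporate; xylene, NaHCO3 (solid), 150 °C, sealed tube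
Reagents that add atoms: none
Why: Claisen [3,3]-sigmatropic rearrangement with suprafacial transfer from the C–O face forms the future C3a–C3 bond cis to the departing oxygen, hence trans to the neighbouring propenyl group, and moves the alkene to C4=C5.

**Step 10**
Reactants: 15 (Z)-propenyl aldehyde
Product: 16 aldoxime
Conditions: NH2OH·HCl, NaOAc, EtOH, rt
Reagents that add atoms: hydroxylamine hydrochloride, Cl.NO
Why: Oxime condensation of the only carbonyl group prepares the nitrile oxide precursor; no stereocentre is affected.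

**Step 11**
Reactants: 16 aldoxime
Product: 18 tricyclic isoxazoline, via nitrile oxide 17 (not isolated)
Conditions: NaOCl (aq), Et3N (cat.), CH2Cl2, 0 °C → rt, high dilution
Reagents that add atoms: none
Why: Intramolecular nitrile oxide–alkene [3+2] cycloaddition closes the trans-fused cyclopentane; suprafacial addition to the Z-alkene fixes C1′ relative to C1, and allylic 1,3-strain (C7a–H eclipsing the Z-alkene) makes the tethered dipole add anti to C7, giving the C1 configuration of the target.

**Step 12**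
Reactants: 18 tricyclic isoxazoline
Product: 20 hydroxy ketone, via hydroxy imine 19 (not isolated)
Conditions: Mo(CO)6 (1 equiv), MeCN–H2O (15:1), 80 °C
Reagents that add atoms: water, O
Why: Reductive N–O cleavage and imine hydrolysis unmask the β-hydroxy ketone (syn-aldol array) without hydrogenating the two alkenes; the C–O bond at C1′ is untouched.

**Step 13**
Reactants: 20 hydroxy ketone
Product: 21 acetate
Conditions: Ac2O, pyridine, DMAP (cat.), CH2Cl2, 0 °C
Reagents that add atoms: acetic anhydride, CC(=O)OC(C)=O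
Why: Mild O-acetylation of the only free hydroxyl at 0 °C avoids β-elimination of the aldol.

**Step 14**
Reactants: 21 acetate
Product: 22 C6 alcohol
Conditions: HF·pyridine, THF, 0 °C → rt
Reagents that add atoms: none
Why: Fluoride-mediated desilylation under weakly acidic conditions frees the allylic C6 hydroxyl without harming the β-acetoxy ketone.

**Step 15**
Reactants: 22 C6 alcohol
Product: 23 epoxy alcohol
Conditions: mCPBA (1.05 equiv), NaHCO3, CH2Cl2, −20 → 0 °C
Reagents that add atoms: 3-chloroperoxybenzoic acid, O=C(OO)c1cccc(Cl)c1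
Why: Henbest epoxidation, in which the pseudo-equatorial allylic C6–OH hydrogen-bonds the peracid and delivers oxygen syn to itself onto the trisubstituted C4=C5 alkene (more reactive than the isopropenyl group), setting the C5–O configuration.

**Step 16**
Reactants: 23 epoxy alcohol
Product: 24 TES ether
Conditions: Et3SiCl, imidazole, DMAP (cat.), DMF, 0 °C → rt
Reagents that add atoms: chlorotriethylsilane, CC[Si](Cl)(CC)CC
Why: Silylation of the single hydroxyl keeps C6–O masked so that the C5 hydroxyl released next can be esterified alone.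

**Step 17**
Reactants: 24 TES ether
Product: 25 exocyclic allylic alcohol
Conditions: (C5H5)2TiCl2 (2.5 equiv), Mn dust, THF, rt; add 24; aq NH4Cl
Reagents that add atoms: none
Why: Nugent–RajanBabu opening by trivalent titanium cleaves the C4–O bond to the tertiary radical, which loses a hydrogen from the unhindered methyl group to a second titanocene chloride, giving the exocyclic methylene with the C5–O bond and its configuration intact.

**Step 18**
Reactants: 25 exocyclic allylic alcohol; 26 (E)-3-methylpent-2-enoic acid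
Product: 27 C5 enoate
Conditions: DCC, DMAP, CH2Cl2, rt
Reagents that add atoms: none
Why: Steglich esterification of the only free (axial allylic) hydroxyl under non-enolising conditions keeps the E-enoate geometry.

**Step 19**
Reactants: 27 C5 enoate
Product: 28 hydroxy enoate
Conditions: HF·pyridine, THF, 0 °C
Reagents that add atoms: none
Why: Selective Si–O cleavage frees the C6 hydroxyl; esters and the β-acetoxy ketone are stable to HF·pyridine.

**Step 20**
Reactants: 28 hydroxy enoate
Product: 29 oxirane alcohol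
Conditions: VO(acac)2 (5 mol %), tBuOOH (1.5 equiv, in decane), CH2Cl2, 0 °C → rt
Reagents that add atoms: tert-butyl hydroperoxide, CC(C)(C)OO
Why: Hydroxyl-directed vanadium-catalysed epoxidation of the homoallylic alcohol; the C6 vanadate delivers oxygen to the alkene face turned towards C6 through a chair-like transition state with the CH2 terminus exo, which should give the (S)-oxirane carbon, while the ester-deactivated methylidene and the enoate stay untouched.

**Step 21**
Reactants: 29 oxirane alcohol; 30 (S)-2-methylbutanoic anhydride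
Product: 31 target
Conditions: DMAP, Et3N, CH2Cl2, 0 °C → rt
Reagents that add atoms: none
Why: DMAP-catalysed acylation with the symmetric anhydride esterifies the equatorial C6 hydroxyl without epimerising the bought (S)-α-centre.

**Compound list**
1 | (R)-(−)-carvone, (5R)-2-methyl-5-(prop-1-en-2-yl)cyclohex-2-en-1-one | CC1=CC[C@@H](C(C)=C)CC1=O | starting material
2 | allyl bromide | C=CCBr | starting material
3 | (5R,6S)-6-allylcarvone (allyl trans to isopropenyl) | CC1=CC[C@@H](C(C)=C)[C@H](CC=C)C1=O | intermediate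
4 | epoxy ketone: 2,3-oxide of 3, oxirane trans to isopropenyl | C[C@@]12O[C@@H]1C[C@@H](C(C)=C)[C@H](CC=C)C2=O | intermediate
5 | epoxy hydrazone of 4 (not isolated) | C[C@@]12O[C@@H]1C[C@@H](C(C)=C)[C@H](CC=C)C2=NN | intermediate
6 | 4-allyl-2-methyl-5-isopropenylcyclohex-2-en-1-ol, OH and allyl both trans to isopropenyl | CC1=C[C@@H](CC=C)[C@H](C(C)=C)C[C@H]1O | intermediate
7 | (4R,5R)-4-allyl-2-methyl-5-isopropenylcyclohex-2-en-1-one | CC1=C[C@@H](CC=C)[C@H](C(C)=C)CC1=O | intermediate
8 | TBS dienol ether of 7 (1-silyloxy-cyclohexa-1(6),2-diene) | CC1=C[C@@H](CC=C)[C@H](C(C)=C)C=C1O[Si](C)(C)C(C)(C)C | intermediate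
9 | silyloxy oxirane from 8, oxirane trans to isopropenyl (not isolated) | CC1=C[C@@H](CC=C)[C@H](C(C)=C)[C@H]2O[C@]21O[Si](C)(C)C(C)(C)C | intermediate
10 | 6-silyloxy enone: 4-allyl-6-(tert-butyldimethylsilyloxy)-2-methyl-5-isopropenylcyclohex-2-en-1-one, OTBS trans to isopropenyl | CC1=C[C@@H](CC=C)[C@H](C(C)=C)[C@@H](O[Si](C)(C)C(C)(C)C)C1=O | intermediate
11 | allyl cyclohexenol: 1-ol of 10, OH cis to isopropenyl and trans to OTBS | CC1=C[C@@H](CC=C)[C@H](C(C)=C)[C@@H](O[Si](C)(C)C(C)(C)C)[C@@H]1O | intermediate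
12 | (Z)-propenyl cyclohexenol: as 11 with (Z)-prop-1-enyl at C4 | CC1=C[C@@H](/C=C\C)[C@H](C(C)=C)[C@@H](O[Si](C)(C)C(C)(C)C)[C@@H]1O | intermediate
13 | ethyl vinyl ether | C=COCC | starting material
14 | allyl vinyl ether of 12 (not isolated) | CC1=C[C@@H](/C=C\C)[C@H](C(C)=C)[C@@H](O[Si](C)(C)C(C)(C)C)[C@@H]1OC=C | intermediate
15 | (Z)-propenyl aldehyde: 2-[4-(tert-butyldimethylsilyloxy)-2-methyl-5-isopropenyl-6-[(Z)-prop-1-enyl]cyclohex-2-en-1-yl]acetaldehyde, CH2CHO trans to propenyl, all four ring substituents alternating | CC1=C[C@H](O[Si](C)(C)C(C)(C)C)[C@@H](C(C)=C)[C@H](/C=C\C)[C@H]1CC=O | intermediate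
16 | aldoxime of 15 | CC1=C[C@H](O[Si](C)(C)C(C)(C)C)[C@@H](C(C)=C)[C@H](/C=C\C)[C@H]1CC=NO | intermediate
17 | nitrile oxide from 16 (not isolated) | CC1=C[C@H](O[Si](C)(C)C(C)(C)C)[C@@H](C(C)=C)[C@H](/C=C\C)[C@H]1CC#[N+][O-] | intermediate
18 | tricyclic isoxazoline: trans-fused hexahydroindene with a 2-isoxazoline fused at C1–C2, ring methyl cis to C7a | CC1=C[C@H](O[Si](C)(C)C(C)(C)C)[C@@H](C(C)=C)[C@H]2[C@H]1CC3=NO[C@H](C)[C@H]23 | intermediate
19 | hydroxy imine (not isolated) | CC1=C[C@H](O[Si](C)(C)C(C)(C)C)[C@@H](C(C)=C)[C@H]2[C@H]1CC(=N)[C@@H]2[C@@H](C)O | intermediate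
20 | hydroxy ketone: trans-fused 6-(TBSO)-1-[(1R)-1-hydroxyethyl]-4-methyl-7-isopropenyl-1,3,3a,6,7,7a-hexahydroinden-2-one | CC1=C[C@H](O[Si](C)(C)C(C)(C)C)[C@@H](C(C)=C)[C@H]2[C@H]1CC(=O)[C@@H]2[C@@H](C)O | intermediate
21 | acetate of 20 | CC1=C[C@H](O[Si](C)(C)C(C)(C)C)[C@@H](C(C)=C)[C@H]2[C@H]1CC(=O)[C@@H]2[C@@H](C)OC(C)=O | intermediate
22 | C6 alcohol (TBS removed) | CC1=C[C@H](O)[C@@H](C(C)=C)[C@H]2[C@H]1CC(=O)[C@@H]2[C@@H](C)OC(C)=O | intermediate
23 | epoxy alcohol: 4,5-oxirane cis to C6–OH | C[C@@]13O[C@@H]1[C@H](O)[C@@H](C(C)=C)[C@H]2[C@H]3CC(=O)[C@@H]2[C@@H](C)OC(C)=O | intermediate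
24 | TES ether of 23 | C[C@@]13O[C@@H]1[C@H](O[Si](CC)(CC)CC)[C@@H](C(C)=C)[C@H]2[C@H]3CC(=O)[C@@H]2[C@@H](C)OC(C)=O | intermediate
25 | exocyclic allylic alcohol: 4-methylidene, C5–OH axial and cis to C6–OTES | C=C1[C@@H]2CC(=O)[C@H]([C@@H](C)OC(C)=O)[C@H]2[C@H](C(C)=C)[C@@H](O[Si](CC)(CC)CC)[C@H]1O | intermediate
26 | (E)-3-methylpent-2-enoic acid | OC(=O)/C=C(\C)CC | starting material
27 | C5 enoate: (E)-3-methylpent-2-enoate of 25 | C=C1[C@@H]2CC(=O)[C@H]([C@@H](C)OC(C)=O)[C@H]2[C@H](C(C)=C)[C@@H](O[Si](CC)(CC)CC)[C@H]1OC(=O)/C=C(\C)CC | intermediate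
28 | hydroxy enoate (C6–OH free) | C=C1[C@@H]2CC(=O)[C@H]([C@@H](C)OC(C)=O)[C@H]2[C@H](C(C)=C)[C@@H](O)[C@H]1OC(=O)/C=C(\C)CC | intermediate
29 | oxirane alcohol: (2S)-2-methyloxiran-2-yl at C7 | C=C1[C@@H]2CC(=O)[C@H]([C@@H](C)OC(C)=O)[C@H]2[C@H]([C@@]2(C)CO2)[C@@H](O)[C@H]1OC(=O)/C=C(\C)CC | intermediate
30 | (S)-2-methylbutanoic anhydride | CC[C@H](C)C(=O)OC(=O)[C@@H](C)CC | starting material
31 | target: (1S,3aR,5S,6R,7S,7aR)-1-[(1R)-1-acetoxyethyl]-4-methylidene-7-[(2S)-2-methyloxiran-2-yl]-6-[(2S)-2-methylbutanoyloxy]-2-oxooctahydro-1H-inden-5-yl (2E)-3-methylpent-2-enoate | C=C1[C@@H]2CC(=O)[C@H]([C@@H](C)OC(C)=O)[C@H]2[C@H]([C@@]2(C)CO2)[C@@H](OC(=O)[C@@H](C)CC)[C@H]1OC(=O)/C=C(\C)CC | target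

**Totals.** Total step count: 21. Longest linear sequence: 21 steps (1 → 31).

**Three steps most likely to fail**

Step 8 (Z-selective isomerisation; risk of E/Z mixtures or over-migration). The fallback sets out from 11 and comes back at 21. The allyl group is isomerised with RuHCl(CO)(PPh3)3 in toluene at 80 °C to the thermodynamically preferred (E)-propenyl cyclohexenol F1. The conditions of step 9 convert it through the allyl vinyl ether F2 into the (E)-propenyl aldehyde F3, and hydroxylamine gives the aldoxime F4. NaOCl generates the nitrile oxide F5, which cyclises to the isoxazoline F6, epimeric at the methyl-bearing carbon. Mo(CO)6 in wet MeCN opens it through the hydroxy imine F7 to the (1′S)-hydroxy ketone F8. A Mitsunobu esterification with acetic acid (PPh3, diisopropyl azodicarboxylate) then inverts C1′ and gives acetate 21 directly, replacing step 13.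

Step 9 (Claisen rearrangement; all four ring substituents must turn axial for the C–O bond to overlap, so high temperature and elimination are risks). The fallback sets out from 12 and comes back at 15. Methyl chloroformate and pyridine give the allylic methyl carbonate F9. Pd(PPh3)4 with sodium dimethyl malonate in THF effects a Tsuji–Trost alkylation; ionisation and attack both proceed with inversion (net retention) and the nucleophile adds at the allyl terminus remote from the silyloxy carbon, giving the malonate F10 with the same configuration as 15. Krapcho demethoxycarbonylation (NaCl, wet DMSO, 150 °C) gives the methyl ester F11, and iBu2AlH at −78 °C reduces it to aldehyde 15.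

Step 20 (directed epoxidation; the two rotamers of the isopropenyl group could erode the selectivity at the oxirane carbon). The fallback sets out from 28 and comes back at 29. Stoichiometric OsO4 with TMEDA in CH2Cl2 at −78 °C performs a hydrogen-bond-directed dihydroxylation from the C6–OH side and gives the osmate ester F12, which aqueous Na2SO3 cleaves to the triol F13. TsCl in pyridine sulfonylates only the primary hydroxyl to the tosylate F14, and Cs2CO3 in MeCN closes the tertiary alkoxide onto the primary carbon to give oxirane 29 with the oxygen on the face chosen in the osmylation.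

**Further compounds**
F1 | step 8 | (E)-propenyl cyclohexenol | CC1=C[C@@H](/C=C/C)[C@H](C(C)=C)[C@@H](O[Si](C)(C)C(C)(C)C)[C@@H]1O
F2 | step 8 | allyl vinyl ether of F1 (not isolated) | CC1=C[C@@H](/C=C/C)[C@H](C(C)=C)[C@@H](O[Si](C)(C)C(C)(C)C)[C@@H]1OC=C
F3 | step 8 | (E)-propenyl aldehyde | CC1=C[C@H](O[Si](C)(C)C(C)(C)C)[C@@H](C(C)=C)[C@H](/C=C/C)[C@H]1CC=O
F4 | step 8 | aldoxime of F3 | CC1=C[C@H](O[Si](C)(C)C(C)(C)C)[C@@H](C(C)=C)[C@H](/C=C/C)[C@H]1CC=NO
F5 | step 8 | nitrile oxide from F4 (not isolated) | CC1=C[C@H](O[Si](C)(C)C(C)(C)C)[C@@H](C(C)=C)[C@H](/C=C/C)[C@H]1CC#[N+][O-]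
F6 | step 8 | isoxazoline epimeric at the methyl-bearing carbon | CC1=C[C@H](O[Si](C)(C)C(C)(C)C)[C@@H](C(C)=C)[C@H]2[C@H]1CC3=NO[C@@H](C)[C@H]23
F7 | step 8 | hydroxy imine from F6 (not isolated) | CC1=C[C@H](O[Si](C)(C)C(C)(C)C)[C@@H](C(C)=C)[C@H]2[C@H]1CC(=N)[C@@H]2[C@H](C)O
F8 | step 8 | (1′S)-hydroxy ketone | CC1=C[C@H](O[Si](C)(C)C(C)(C)C)[C@@H](C(C)=C)[C@H]2[C@H]1CC(=O)[C@@H]2[C@H](C)O
F9 | step 9 | allylic methyl carbonate of 12 | CC1=C[C@@H](/C=C\C)[C@H](C(C)=C)[C@@H](O[Si](C)(C)C(C)(C)C)[C@@H]1OC(=O)OC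
F10 | step 9 | dimethyl malonate adduct | CC1=C[C@H](O[Si](C)(C)C(C)(C)C)[C@@H](C(C)=C)[C@H](/C=C\C)[C@H]1C(C(=O)OC)C(=O)OC
F11 | step 9 | methyl ester | CC1=C[C@H](O[Si](C)(C)C(C)(C)C)[C@@H](C(C)=C)[C@H](/C=C\C)[C@H]1CC(=O)OC
F12 | step 20 | osmate ester of 28 with TMEDA (not isolated) | C=C1[C@@H]2CC(=O)[C@H]([C@@H](C)OC(C)=O)[C@H]2[C@H]([C@@]2(C)CO[Os](=O)(=O)O2)[C@@H](O)[C@H]1OC(=O)/C=C(\C)CC.CN(C)CCN(C)C
F13 | step 20 | triol | C=C1[C@@H]2CC(=O)[C@H]([C@@H](C)OC(C)=O)[C@H]2[C@H]([C@](C)(O)CO)[C@@H](O)[C@H]1OC(=O)/C=C(\C)CC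
F14 | step 20 | primary tosylate | C=C1[C@@H]2CC(=O)[C@H]([C@@H](C)OC(C)=O)[C@H]2[C@H]([C@](C)(O)COS(=O)(=O)c2ccc(C)cc2)[C@@H](O)[C@H]1OC(=O)/C=C(\C)CC
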